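(Readings and results were generated by integration with constants of no real substance; noise was put on by code.)

A late slope of 0.248 min⁻¹ in Monday's Z against 0.568 min⁻¹ in Wednesday's was what I decided by. The decision was which recipe to repeat for longer chains.

in all of them: G 2.8 mM
- Monday's: Z 0.14 M; run made earlier
- Wednesday's: Z 0.53 M; run made earlier
- zeta: Z 0.20 M; time 15 min
- delta: Z 0.80 M; time 15 min

| run | time / min | D / % | Z / % |
|---|---|---|---|
| Monday's | 1.50 | 9.4 | 89.3 |
| Monday's | 3.00 | 30.4 | 68.6 |
| Monday's | 5.00 | 51.3 | 46.8 |
| Monday's | 6.00 | 59.2 | 37.9 |
| Monday's | 8.00 | 73.7 | 23.1 |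
| Wednesday's | 0.667 | 10.9 | 90.6 |
| Wednesday's | 1.00 | 19.3 | 81.7 |
| Wednesday's | 2.00 | 44.4 | 53.6 |
| Wednesday's | 4.00 | 79.3 | 17.2 |
| Wednesday's | 8.00 | 95.8 | 0.3 |

(readings scatter by 1 percentage point)

- the average divides the monomer in chains by the number of chains begun, living and dead together
- on the list of suspects stand: Z + G -> Q + D; Z + Q -> D + Q; 2 G -> E; Z -> J; Z -> X
- the earlier runs do not show the number of chains; that part of a forecast is a guess

- which of the two ends with the longer chains by the average number of monomer units in a chain (chains begun, living or dead) ("neither" if they lie within 10%) (zeta / delta / neither)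
- average number of monomer units in a chain (chains begun, living or dead) at the end, zeta
- average number of monomer units in a chain (chains begun, living or dead) at the end, delta

I took Monday's first-order slope from 6.00 min to 8.00 min and Wednesday's from 2.00 min to 4.00 min. With Z + Q -> D + Q among the suspects, such a slope is a pseudo-first-order constant that counts the living ends Q, and each Q is a chain begun. Wednesday's charge of Z was 3.79 times Monday's and the slope read 2.29 times as high, so I read the ends as going with the charge to the power 0.624.

Length is monomer in chains over chains begun, which gave me the length exponent, the power of the Z charge to which the final average length rises at this G: 0.376. One would mean ends unmoved by the charge, and zero would mean ends rising in step with it. Mine lay between, which on the suspects reads as G shared between starting chains and coupling into E.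

From zeta to delta the charge rises 4.00 times, so I expected delta's chains longer by a factor of 1.68, more than the 10% margin, and I chose delta. That factor rests on the readings at the ends of those two stretches and carries their scatter of 1 percentage point. The runs show no chain number, so I committed to no absolute length. I would watch the late slope of Z, which the same power puts at 0.309 min⁻¹ in zeta and 0.735 min⁻¹ in delta.

The forecast also chose delta, with 180 for zeta and 330 for delta, a ratio of 1.83 where mine was 1.68, and it wrote: “The chain counts are a guess”.

The flask chose delta.

    Z + G → Q + D (k = 0.00460 M⁻¹ s⁻¹)
    Z + Q → D + Q, rate k2*[Q]*[Z] (k = 23.0 M⁻¹ s⁻¹)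
    2 G → E (k = 3.20 M⁻¹ s⁻¹)
    Z → J (k = 4.30 × 10⁻⁶ s⁻¹)
    Z → X (k = 8.50 × 10⁻⁵ s⁻¹)

Zeta ended at 871 and delta at 1460, a ratio of 1.68, and the forecast's lengths stood too low by factors of 4.84 and 4.42. The neighbouring flask is zeta with 0.34 M of Z. The length exponent gives it a factor of 1.22 on zeta's length, which makes 1060. The neighbouring flask gave 1060.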